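**Assumption:** the target is taken exactly as drawn, which I read as an all-trans (1S,2S,3R) 1-aryl-2,3-dimethyltetralin whose pendant-aryl oxygen carries an erythro (1S,2R) 1-aryl-1-hydroxypropan-2-yl group. Compound 4 and 1-propynylmagnesium bromide solution are treated as commercial.

## Retrosynthetic overview

1. Target 16 ⇒ O-debenzylation of 15; the carbinol centre comes from chelation-controlled reduction of α-aryloxy ketone 14, made from a Weinreb amide and an aryl Grignard.
2. The alkyl–O–aryl bond and its stereocentre come from a Mitsunobu inversion of ethyl (S)-lactate with core phenol 10.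
3. Core 10 ⇒ intramolecular Friedel–Crafts closure of a p-hydroxybenzylic cation, generated by DDQ benzylic oxidation of mono-phenol 8. This is the only ring formed in the synthesis; both aromatic rings are purchased.
4. 8 ⇒ (2R,3R)-dibenzylbutane 7 ⇒ double asymmetric hydrogenation of (E,E)-diene 6 (proposed new step; sets both methyl-bearing stereocentres).
5. 6 ⇒ zirconocene cross-coupling of aryl propynes 3 and 5, each one step from a 4-bromoguaiacol ether.

## Route

**Step 1**
Reactants: 1, 4-bromo-2-methoxyphenol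
Product: 2, tert-butyl(4-bromo-2-methoxyphenoxy)dimethylsilane
Conditions: TBSCl, imidazole, DMF, rt
Reagents that add atoms: TBSCl, CC(C)(C)[Si](C)(C)Cl
Why: Standard phenol silylation; TBS later distinguishes this ring (the future pendant aryl) from the benzyl-protected ring.

**Step 2**
Reactants: 2
Product: 3, tert-butyl[2-methoxy-4-(prop-1-yn-1-yl)phenoxy]dimethylsilane
Conditions: CH3C≡CMgBr (0.5 M in THF), ZnBr2; Pd(PPh3)4 (5 mol %), THF, 65 °C
Reagents that add atoms: 1-propynylmagnesium bromide, CC#C[Mg]Br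
Why: Negishi alkynylation of an aryl bromide; the aryl silyl ether tolerates the alkynylzinc reagent.

**Step 3**
Reactants: 4, 1-(benzyloxy)-4-bromo-2-methoxybenzene
Product: 5, 1-(benzyloxy)-2-methoxy-4-(prop-1-yn-1-yl)benzene
Conditions: CH3C≡CMgBr, ZnBr2; Pd(PPh3)4 (5 mol %), THF, 65 °C
Reagents that add atoms: 1-propynylmagnesium bromide, CC#C[Mg]Br
Why: Same Negishi alkynylation as step 2.

**Step 4**
Reactants: 5 and 3
Product: 6, (1E,3E)-1-[4-(benzyloxy)-3-methoxyphenyl]-4-[4-(tert-butyldimethylsilyloxy)-3-methoxyphenyl]-2,3-dimethylbuta-1,3-diene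
Conditions: Cp2ZrCl2, EtMgBr (2 equiv), THF, −78 °C; add 5, 0 °C, 3 h; add 3, 50 °C, 3 h; then 1 M HCl, 0 °C
Reagents that add atoms: none beyond 3 and 5 (the two vinylic H come from the acid quench)
Why: Zirconocene–ethylene mediated stepwise cross-coupling of two alkynes (zirconacyclopentene, then zirconacyclopentadiene); aryl groups sit α to Zr so the C–C bond forms between the methyl-bearing carbons, and protonolysis with retention gives the E,E diene.

**Step 5**
Reactants: 6
Product: 7, (2R,3R)-1-[4-(benzyloxy)-3-methoxyphenyl]-4-[4-(tert-butyldimethylsilyloxy)-3-methoxyphenyl]-2,3-dimethylbutane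
Conditions: [Ir(cod)(ThrePHOX-type N,P ligand)]BArF (2 mol %; ligand enantiomer that reduces (E)-1-aryl-2-methylalkenes to the R methine), H2 (50 bar), CH2Cl2, 25 °C
Reagents that add atoms: none (H2 only)
Why: Proposed new method: double asymmetric hydrogenation of a 2,3-dialkyl-1,4-diaryl-1,3-diene, which to my knowledge has not been shown; the 2,3-dimethyl diene is twisted out of conjugation, so each (E)-ArCH=C(Me)R unit should react as an isolated trisubstituted styrene through the usual Ir(III)/Ir(V) dihydride syn-addition, with the ligand selecting the same enantioface twice to give the (R,R) product, while any facial error is diverted to the separable meso-like diastereomer and so raises the ee of 7; the closest known reaction type is Ir–N,P hydrogenation of unfunctionalized (E)-1-aryl-2-methylalkenes and of isolated polyenes.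

**Step 6**
Reactants: 7
Product: 8, 4-[(2R,3R)-4-(4-(benzyloxy)-3-methoxyphenyl)-2,3-dimethylbutyl]-2-methoxyphenol
Conditions: TBAF, THF, 0 °C
Reagents that add atoms: none
Why: Fluoride desilylation frees only the phenol on the future pendant ring; the benzyl ether is untouched.

**Step 7**
Reactants: 8
Product: 9, 4-[(2S,3R)-4-(4-(benzyloxy)-3-methoxyphenyl)-1-methoxy-2,3-dimethylbutyl]-2-methoxyphenol (mixture of C1 epimers, inconsequential)
Conditions: DDQ (1.0 equiv, slow addition), CH2Cl2–MeOH 4:1, 0 °C
Reagents that add atoms: methanol, CO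
Why: DDQ dehydrogenation of a p-alkylphenol to the p-quinone methide with methanol trapping occurs only at the benzylic carbon para to the free OH, so the two otherwise equivalent benzylic positions are differentiated; the descriptor change at C2 is a CIP priority change only.

**Step 8**
Reactants: 9
Product: 10, 4-[(1S,2S,3R)-7-(benzyloxy)-6-methoxy-2,3-dimethyl-1,2,3,4-tetrahydronaphthalen-1-yl]-2-methoxyphenol
Conditions: TFA (2 equiv), CH2Cl2 (0.01 M), −20 → 0 °C
Reagents that add atoms: none (MeOH is lost)
Why: Ionization to the p-hydroxybenzylic cation and intramolecular Friedel–Crafts alkylation para to the OMe of the benzyloxy ring closes the tetralin through a chair-like transition state with the aryl and both methyls equatorial, setting C1 as S, trans to the C2 methyl.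

**Step 9**
Reactants: 10 and 11, ethyl (S)-lactate
Product: 12, ethyl (2R)-2-{4-[(1S,2S,3R)-7-(benzyloxy)-6-methoxy-2,3-dimethyl-1,2,3,4-tetrahydronaphthalen-1-yl]-2-methoxyphenoxy}propanoate
Conditions: PPh3, DIAD, THF, 0 °C → rt
Reagents that add atoms: none beyond 10 and 11
Why: Mitsunobu etherification of the only free OH proceeds with clean SN2 inversion of the lactate carbinol, (S) → (R), which is the configuration of the aryloxy-bearing carbon of the target.

**Step 10**
Reactants: 12
Product: 13, (2R)-2-{4-[(1S,2S,3R)-7-(benzyloxy)-6-methoxy-2,3-dimethyl-1,2,3,4-tetrahydronaphthalen-1-yl]-2-methoxyphenoxy}-N-methoxy-N-methylpropanamide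
Conditions: MeNH(OMe)·HCl, i-PrMgCl, THF, −20 °C
Reagents that add atoms: N,O-dimethylhydroxylamine hydrochloride, CNOC.Cl
Why: Direct ester-to-Weinreb-amide aminolysis with the magnesium amide at low temperature, which should leave the α-aryloxy stereocentre intact.

**Step 11**
Reactants: 13 and 4 (as its Grignard reagent)
Product: 14, (2R)-1-[4-(benzyloxy)-3-methoxyphenyl]-2-{4-[(1S,2S,3R)-7-(benzyloxy)-6-methoxy-2,3-dimethyl-1,2,3,4-tetrahydronaphthalen-1-yl]-2-methoxyphenoxy}propan-1-one
Conditions: 4, Mg, THF; add to 13, THF, −20 → 0 °C; cold NH4Cl quench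
Reagents that add atoms: none beyond 4 and 13
Why: Weinreb ketone synthesis; the stable chelated tetrahedral intermediate prevents over-addition and keeps the enolizable α-centre masked until the cold quench.

**Step 12**
Reactants: 14
Product: 15, (1S,2R)-1-[4-(benzyloxy)-3-methoxyphenyl]-2-{4-[(1S,2S,3R)-7-(benzyloxy)-6-methoxy-2,3-dimethyl-1,2,3,4-tetrahydronaphthalen-1-yl]-2-methoxyphenoxy}propan-1-ol
Conditions: Zn(BH4)2, Et2O, −30 → 0 °C (crude 14 used at once)
Reagents that add atoms: none (hydride only)
Why: Cram-chelate reduction: Zn bridges the carbonyl and the α-aryloxy/ortho-OMe oxygens and hydride is delivered from the face bearing the α-H, giving the anti (erythro) alcohol, (1S) from the (2R) ketone.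

**Step 13**
Reactants: 15
Product: 16, (1S,2R)-1-(4-hydroxy-3-methoxyphenyl)-2-{4-[(1S,2S,3R)-7-hydroxy-6-methoxy-2,3-dimethyl-1,2,3,4-tetrahydronaphthalen-1-yl]-2-methoxyphenoxy}propan-1-ol (target)
Conditions: H2 (1 atm), 10 % Pd/C, EtOAc (trace NaHCO3), rt, monitored
Reagents that add atoms: none
Why: Hydrogenolysis of the two aryl benzyl ethers under neutral, buffered conditions is faster than cleavage of the secondary benzylic alcohol, and no stereocentre is affected.

## Compound list

1 | 4-bromo-2-methoxyphenol | COc1cc(Br)ccc1O | starting material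
2 | tert-butyl(4-bromo-2-methoxyphenoxy)dimethylsilane | COc1cc(Br)ccc1O[Si](C)(C)C(C)(C)C | intermediate
3 | tert-butyl[2-methoxy-4-(prop-1-yn-1-yl)phenoxy]dimethylsilane | CC#Cc1ccc(O[Si](C)(C)C(C)(C)C)c(OC)c1 | intermediate
4 | 1-(benzyloxy)-4-bromo-2-methoxybenzene | COc1cc(Br)ccc1OCc1ccccc1 | starting material
5 | 1-(benzyloxy)-2-methoxy-4-(prop-1-yn-1-yl)benzene | CC#Cc1ccc(OCc2ccccc2)c(OC)c1 | intermediate
6 | (1E,3E)-1-[4-(benzyloxy)-3-methoxyphenyl]-4-[4-(TBSO)-3-methoxyphenyl]-2,3-dimethylbuta-1,3-diene | COc1cc(/C=C(C)/C(C)=C/c2ccc(O[Si](C)(C)C(C)(C)C)c(OC)c2)ccc1OCc1ccccc1 | intermediate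
7 | (2R,3R)-1-[4-(benzyloxy)-3-methoxyphenyl]-4-[4-(TBSO)-3-methoxyphenyl]-2,3-dimethylbutane | COc1cc(C[C@@H](C)[C@H](C)Cc2ccc(O[Si](C)(C)C(C)(C)C)c(OC)c2)ccc1OCc1ccccc1 | intermediate
8 | 4-[(2R,3R)-4-(4-(benzyloxy)-3-methoxyphenyl)-2,3-dimethylbutyl]-2-methoxyphenol | COc1cc(C[C@@H](C)[C@H](C)Cc2ccc(OCc3ccccc3)c(OC)c2)ccc1O | intermediate
9 | 4-[(2S,3R)-4-(4-(benzyloxy)-3-methoxyphenyl)-1-methoxy-2,3-dimethylbutyl]-2-methoxyphenol (C1 epimers) | COc1cc(C(OC)[C@@H](C)[C@H](C)Cc2ccc(OCc3ccccc3)c(OC)c2)ccc1O | intermediate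
10 | 4-[(1S,2S,3R)-7-(benzyloxy)-6-methoxy-2,3-dimethyl-1,2,3,4-tetrahydronaphthalen-1-yl]-2-methoxyphenol | COc1cc([C@H]2c3cc(OCc4ccccc4)c(OC)cc3C[C@@H](C)[C@@H]2C)ccc1O | intermediate
11 | ethyl (S)-lactate | CCOC(=O)[C@H](C)O | starting material
12 | ethyl (2R)-2-{4-[(1S,2S,3R)-7-(benzyloxy)-6-methoxy-2,3-dimethyltetralin-1-yl]-2-methoxyphenoxy}propanoate | CCOC(=O)[C@@H](C)Oc1ccc([C@H]2c3cc(OCc4ccccc4)c(OC)cc3C[C@@H](C)[C@@H]2C)cc1OC | intermediate
13 | (2R)-Weinreb amide of 12 | CON(C)C(=O)[C@@H](C)Oc1ccc([C@H]2c3cc(OCc4ccccc4)c(OC)cc3C[C@@H](C)[C@@H]2C)cc1OC | intermediate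
14 | (2R)-1-[4-(benzyloxy)-3-methoxyphenyl]-2-(aryloxy)propan-1-one | COc1cc(C(=O)[C@@H](C)Oc2ccc([C@H]3c4cc(OCc5ccccc5)c(OC)cc4C[C@@H](C)[C@@H]3C)cc2OC)ccc1OCc1ccccc1 | intermediate
15 | (1S,2R)-1-[4-(benzyloxy)-3-methoxyphenyl]-2-(aryloxy)propan-1-ol, bis-benzyl ether of the target | COc1cc([C@H](O)[C@@H](C)Oc2ccc([C@H]3c4cc(OCc5ccccc5)c(OC)cc4C[C@@H](C)[C@@H]3C)cc2OC)ccc1OCc1ccccc1 | intermediate
16 | CID 53359464 | COc1cc([C@H](O)[C@@H](C)Oc2ccc([C@H]3c4cc(O)c(OC)cc4C[C@@H](C)[C@@H]3C)cc2OC)ccc1O | target

## Summary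

Total steps: 13. Longest linear sequence: 12 (1 → 2 → 3 → 6 → 7 → 8 → 9 → 10 → 12 → 13 → 14 → 15 → 16).

Steps most likely to fail:

1. **Step 5 (proposed new hydrogenation).** Risks are 1,4-reduction or isomerization to the tetrasubstituted alkene, a stalled second reduction, or too much meso-like diastereomer. Fallback (known chemistry): build 7 by the chiral-lactone route. Stobbe condensation of 4-(benzyloxy)-3-methoxybenzaldehyde with dimethyl succinate, Rh–bisphosphine asymmetric hydrogenation of the half-ester, and reduction/lactonization give the β-(arylmethyl)-γ-butyrolactone. Trans-selective enolate alkylation with 4-(TBSO)-3-methoxybenzyl bromide, then LiAlH4, bis-mesylation and LiAlH4 convert the lactone into the two methyl groups.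

2. **Step 7 (DDQ benzylic oxidation).** Risks are over-oxidation and phenol coupling. Fallback: carry the C1 oxygen in from the start instead of oxidizing a C–H. Aldol of the same lactone enolate with 4-(TBSO)-3-methoxybenzaldehyde, acid-mediated cyclization of the benzylic alcohol to the aryltetralin lactone, lactone-to-dimethyl reduction (LiAlH4; MsCl; LiAlH4) and desilylation give 10.

3. **Step 4 (zirconocene cross-coupling).** Risks are incomplete cross-selectivity or α/β regiochemistry. Fallback: Suzuki–Miyaura coupling of two geometrically defined alkenyl partners. Cu-catalysed syn-hydroboration of 3 and 5 gives the (Z)-ArCH=C(Bpin)CH3 boronates; one is converted to the alkenyl bromide with CuBr2 and the two are coupled under Pd catalysis to give 6.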